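**Strategy.** In labdane numbering, ring B of the target is a cyclohexene that shares the C5–C10 bond with ring A and carries C17 on C8 and the side chain on C9. Shifting its alkene from C7–C8 to C6–C7 exposes a Diels–Alder ring, so the skeleton is cut at C5–C10 and C8–C9. One thermal intramolecular cycloaddition of an acyclic (2E,4E)-dienoate (C5–C8) onto the E-trisubstituted C9–C10 alkene, linked by the C1–C4 chain, closes rings A and B and sets C5, C9 and C10. The triene comes from (S)-citronellol (C13) and carries a removable (R)-silyloxy group at C2 that selects the π-face.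

Key step: step 13

Remark on the chemistry: C13 lies too far from the reacting carbons to distinguish the two π-face pairings, so an equatorial 2-silyloxy group, whose axial alternative would be syn to both the axial C4 methyl and the C10 methyl, is added to the tether and removed after ring closure; the carbon skeletons of triene and adduct are otherwise unchanged, and labdane numbering is used for all positions.

**Step 1**
Reactants: 1 (S)-citronellol
Product: 2 tert-butyl{[(3S)-3,7-dimethyloct-6-en-1-yl]oxy}diphenylsilane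
Conditions: TBDPSCl, imidazole, DMF, 0 °C → rt
Reagents that add atoms: tert-butyl(chloro)diphenylsilane, CC(C)(C)[Si](Cl)(c1ccccc1)c1ccccc1
Why: Imidazole-promoted silyl ether formation masks the only hydroxyl (C15–OH) with a group that should survive organometallics, hydrides, base and 185 °C and is removed by fluoride at the end; C13 is untouched.

**Step 2**
Reactants: 2 tert-butyl{[(3S)-3,7-dimethyloct-6-en-1-yl]oxy}diphenylsilane
Product: 4 (4S)-6-[(tert-butyldiphenylsilyl)oxy]-4-methylhexanal, via ozonide 3 (not isolated)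
Conditions: O3, CH2Cl2, −78 °C; then PPh3, −78 °C → rt
Reagents that add atoms: ozone, [O-][O+]=O
Why: Ozonolysis with reductive work-up cleaves the only alkene and should give the aldehyde whose carbonyl carbon is C9, leaving the silyl ether and C13 unchanged.

**Step 3**
Reactants: 4 (4S)-6-[(tert-butyldiphenylsilyl)oxy]-4-methylhexanal; 5 isopropenylmagnesium bromide
Product: 6 (3RS,6S)-8-[(tert-butyldiphenylsilyl)oxy]-2,6-dimethyloct-1-en-3-ol
Conditions: THF, −78 → 0 °C; then H2O/aq. NH4Cl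
Reagents that add atoms: none
Why: Grignard 1,2-addition to the unhindered aldehyde brings in C10, C20 and C1; the carbinol centre forms as both epimers, which is immaterial because it becomes sp2 in step 4.

**Step 4**
Reactants: 6 (3RS,6S)-8-[(tert-butyldiphenylsilyl)oxy]-2,6-dimethyloct-1-en-3-ol; 7 triethyl orthoacetate
Product: 9 ethyl (4E,8S)-10-[(tert-butyldiphenylsilyl)oxy]-4,8-dimethyldec-4-enoate, via ketene acetal 8 (not isolated)
Conditions: EtCO2H (cat.), neat 7, 140 °C, EtOH distilled off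
Reagents that add atoms: none
Why: Johnson–Claisen rearrangement through a chair with the C11 chain equatorial should give the E C9=C10 alkene (C20 cis to C11) and adds C2 and C3.

**Step 5**
Reactants: 9 ethyl (4E,8S)-10-[(tert-butyldiphenylsilyl)oxy]-4,8-dimethyldec-4-enoate
Product: 10 (4E,8S)-10-[(tert-butyldiphenylsilyl)oxy]-4,8-dimethyldec-4-enal
Conditions: i-Bu2AlH (1.05 equiv), CH2Cl2, −78 °C; MeOH, then aq. KNaC4H4O6
Reagents that add atoms: none
Why: Partial ester reduction by i-Bu2AlH at −78 °C stops at the aluminium hemiacetal, which should release the C3 aldehyde on work-up.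

**Step 6**
Reactants: 10 (4E,8S)-10-[(tert-butyldiphenylsilyl)oxy]-4,8-dimethyldec-4-enal
Product: 12 (2R,4E,8S)-2-(anilinooxy)-10-[(tert-butyldiphenylsilyl)oxy]-4,8-dimethyldec-4-en-1-ol, via anilinooxy aldehyde 11 (not isolated)
Conditions: L-proline (20 mol %), PhNO, CHCl3, 4 °C; then NaBH4, EtOH, 0 °C
Reagents that add atoms: nitrosobenzene, O=Nc1ccccc1
Why: Proline-catalysed α-aminoxylation: the E-enamine of L-proline is attacked by the nitroso oxygen on the face of the carboxylic acid (Re face), which sets 2R, and immediate NaBH4 reduction protects the labile α-oxy aldehyde from racemisation.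

**Step 7**
Reactants: 12 (2R,4E,8S)-2-(anilinooxy)-10-[(tert-butyldiphenylsilyl)oxy]-4,8-dimethyldec-4-en-1-ol
Product: 13 (2R,4E,8S)-10-[(tert-butyldiphenylsilyl)oxy]-4,8-dimethyldec-4-ene-1,2-diol
Conditions: Zn, AcOH, THF, rt
Reagents that add atoms: none
Why: Reductive N–O cleavage by zinc in acetic acid frees the 2-hydroxyl without touching the alkene, the silyl ether or the C2–O bond.

**Step 8**
Reactants: 13 (2R,4E,8S)-10-[(tert-butyldiphenylsilyl)oxy]-4,8-dimethyldec-4-ene-1,2-diol
Product: 15 (2R)-2-{(2E,6S)-8-[(tert-butyldiphenylsilyl)oxy]-2,6-dimethyloct-2-en-1-yl}oxirane, via primary tosylate 14 (not isolated)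
Conditions: NaH (2.5 equiv), 1-(p-tolylsulfonyl)imidazole, THF, 0 °C → rt
Reagents that add atoms: none
Why: Selective sulfonylation of the primary alkoxide followed by intramolecular Williamson displacement closes the epoxide at C3, so the C2–O bond is never broken and 2R is retained.

**Step 9**
Reactants: 15 (2R)-2-{(2E,6S)-8-[(tert-butyldiphenylsilyl)oxy]-2,6-dimethyloct-2-en-1-yl}oxirane; 16 isobutyronitrile
Product: 17 (4R,6E,10S)-12-[(tert-butyldiphenylsilyl)oxy]-4-hydroxy-2,2,6,10-tetramethyldodec-6-enenitrile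
Conditions: 16, LiN(i-Pr)2, THF, −78 °C; then 15, −78 °C → rt; H2O at 0 °C
Reagents that add atoms: none
Why: SN2 opening of the terminal epoxide at its CH2 (C3) by the lithiated nitrile forms C3–C4 and brings in C4, C5 and both C4 methyl groups, leaving C2 untouched.

**Step 10**
Reactants: 17 (4R,6E,10S)-12-[(tert-butyldiphenylsilyl)oxy]-4-hydroxy-2,2,6,10-tetramethyldodec-6-enenitrile
Product: 18 (4R,6E,10S)-4-[(tert-butyldimethylsilyl)oxy]-12-[(tert-butyldiphenylsilyl)oxy]-2,2,6,10-tetramethyldodec-6-enenitrile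
Conditions: TBSOTf, 2,6-lutidine, CH2Cl2, −78 → 0 °C
Reagents that add atoms: tert-butyldimethylsilyl trifluoromethanesulfonate, CC(C)(C)[Si](C)(C)OS(=O)(=O)C(F)(F)F
Why: Silyl triflate silylation of the secondary alcohol gives the 2-OTBS group, which blocks oxa-Michael addition to the later dienoate, acts as the conformational controller in step 13 and can be cleaved in the presence of the primary TBDPS ether.

**Step 11**
Reactants: 18 (4R,6E,10S)-4-[(tert-butyldimethylsilyl)oxy]-12-[(tert-butyldiphenylsilyl)oxy]-2,2,6,10-tetramethyldodec-6-enenitrile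
Product: 19 (4R,6E,10S)-4-[(tert-butyldimethylsilyl)oxy]-12-[(tert-butyldiphenylsilyl)oxy]-2,2,6,10-tetramethyldodec-6-enal
Conditions: i-Bu2AlH (1.5 equiv), toluene, −78 °C; then aq. AcOH–NaOAc (pH 5), 0 °C
Reagents that add atoms: water, O
Why: Nitrile half-reduction: i-Bu2AlH adds once and the N-aluminio imine is hydrolysed on mildly acidic work-up to the non-enolisable α-quaternary C5 aldehyde.

**Step 12**
Reactants: 19 (4R,6E,10S)-4-[(tert-butyldimethylsilyl)oxy]-12-[(tert-butyldiphenylsilyl)oxy]-2,2,6,10-tetramethyldodec-6-enal; 20 methyl (2E)-4-(dimethoxyphosphoryl)but-2-enoate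
Product: 21 methyl (2E,4E,8R,10E,14S)-8-[(tert-butyldimethylsilyl)oxy]-16-[(tert-butyldiphenylsilyl)oxy]-6,6,10,14-tetramethylhexadeca-2,4,10-trienoate
Conditions: 20, LiN(SiMe3)2, THF, −78 °C; then 19, −78 → 0 °C
Reagents that add atoms: none
Why: Vinylogous Horner–Wadsworth–Emmons olefination of a non-enolisable aldehyde; reversible addition with the bulky neopentyl-type partner should give the E C5=C6 alkene, while the C7=C8 E geometry comes from the reagent.

**Step 13**
Reactants: 21 methyl (2E,4E,8R,10E,14S)-8-[(tert-butyldimethylsilyl)oxy]-16-[(tert-butyldiphenylsilyl)oxy]-6,6,10,14-tetramethylhexadeca-2,4,10-trienoate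
Product: 22 methyl (13S)-2α-[(tert-butyldimethylsilyl)oxy]-15-[(tert-butyldiphenylsilyl)oxy]labd-6-en-17-oate (8β-ester; 5α-H; 9α-H; 10β-methyl)
Conditions: 1,2-dichlorobenzene (0.01 M), BHT (0.1 equiv), Ar, 185 °C, sealed vessel
Reagents that add atoms: none
Why: Concerted, suprafacial [4+2] cycloaddition in which the dienoate carbons C5–C8 add across the C9=C10 alkene, forming C5–C10 and C8–C9 in one thermal step. The closest known reaction type is the thermal type 1 intramolecular Diels–Alder reaction of 1,7,9-decatrienes with an unactivated dienophile, which gives octalins. Ring B is closed as the six-membered cycloadduct ring, and ring A is closed at the same time because the four-carbon chain C1–C4 already joins the diene terminus C5 to the dienophile carbon C10 and folds into a chair. C9 and C10 follow from the E alkene (C11 and C20 stay cis), the trans C5/C10 fusion from the chair-like transition state with the tether exo and C20 endo, C8 (β-ester, cis to C11) from the E geometry of the dienoate terminus, and the absolute sense from the R-configured C2 silyloxy group, which stays equatorial because in the chair of the other π-face pairing it would be axial and syn to both the axial C4 methyl and C20. The step needs trans over cis fusion and one π-face: the first rests on the exo-tether chair expected for an E,E-diene with a quaternary allylic carbon, the second on the C2 group, and any cis-fused or 2β isomer is a ring diastereomer that chromatography should remove. C8 needs no control since it becomes sp2 in step 14.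

**Step 14**
Reactants: 22 methyl (13S)-2α-[(tert-butyldimethylsilyl)oxy]-15-[(tert-butyldiphenylsilyl)oxy]labd-6-en-17-oate
Product: 23 methyl (13S)-2α-[(tert-butyldimethylsilyl)oxy]-15-[(tert-butyldiphenylsilyl)oxy]labd-7-en-17-oate
Conditions: DBU, toluene, 110 °C
Reagents that add atoms: none
Why: Base-mediated 1,3-prototropic shift through the C8 dienolate moves the alkene into conjugation with the ester under thermodynamic control and erases the C8 centre; C9 is not acidified and keeps its configuration.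

**Step 15**
Reactants: 23 methyl (13S)-2α-[(tert-butyldimethylsilyl)oxy]-15-[(tert-butyldiphenylsilyl)oxy]labd-7-en-17-oate
Product: 24 methyl (13S)-15-[(tert-butyldiphenylsilyl)oxy]-2α-hydroxylabd-7-en-17-oate
Conditions: camphorsulfonic acid (cat.), MeOH–CH2Cl2, rt
Reagents that add atoms: none
Why: Acid-catalysed methanolysis (selective silyl ether cleavage) should remove the secondary TBS ether well before the far more acid-stable primary TBDPS ether.

**Step 16**
Reactants: 24 methyl (13S)-15-[(tert-butyldiphenylsilyl)oxy]-2α-hydroxylabd-7-en-17-oate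
Product: 25 methyl (13S)-15-[(tert-butyldiphenylsilyl)oxy]-2α-[(phenoxycarbonothioyl)oxy]labd-7-en-17-oate
Conditions: PhOC(S)Cl, pyridine, DMAP (cat.), CH2Cl2, rt
Reagents that add atoms: O-phenyl chlorothionoformate, S=C(Cl)Oc1ccccc1
Why: Acylation of the unhindered equatorial 2α-hydroxyl gives the thionocarbonate required for radical deoxygenation.

**Step 17**
Reactants: 25 methyl (13S)-15-[(tert-butyldiphenylsilyl)oxy]-2α-[(phenoxycarbonothioyl)oxy]labd-7-en-17-oate
Product: 26 methyl (13S)-15-[(tert-butyldiphenylsilyl)oxy]labd-7-en-17-oate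
Conditions: Bu3SnH, AIBN (cat.), toluene, 100 °C
Reagents that add atoms: none
Why: Barton–McCombie deoxygenation: stannyl radical addition to C=S, β-scission to the secondary C2 radical and hydrogen transfer from Bu3SnH remove the controller, and the remote conjugated ester should not interfere.

**Step 18**
Reactants: 26 methyl (13S)-15-[(tert-butyldiphenylsilyl)oxy]labd-7-en-17-oate
Product: 28 (13S)-15-hydroxylabd-7-en-17-oic acid, via hydroxy ester 27 (not isolated)
Conditions: Bu4NF, THF, rt; then KOH, MeOH–H2O, 70 °C; then aq. HCl to pH 2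
Reagents that add atoms: potassium hydroxide, [K+].[OH-]
Why: Fluoride-mediated desilylation frees the C15 alcohol and saponification of the conjugated methyl ester in the same flask gives the acid; no stereocentre is involved.

**Step 19**
Reactants: 28 (13S)-15-hydroxylabd-7-en-17-oic acid
Product: 29 (13S)-15-acetoxylabd-7-en-17-oic acid (5S,9R,10S,13S; the target)
Conditions: Ac2O, pyridine, DMAP (cat.), CH2Cl2, 0 °C → rt; aq. NaHCO3 work-up, then pH 3
Reagents that add atoms: acetic anhydride, CC(=O)OC(C)=O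
Why: Nucleophile-catalysed O-acetylation of the primary alcohol; any mixed anhydride formed at the hindered C17 acid is hydrolysed during the bicarbonate work-up.

**Compound list**

1 | (S)-citronellol, (3S)-3,7-dimethyloct-6-en-1-ol | C[C@@H](CCC=C(C)C)CCO | starting material
2 | tert-butyl{[(3S)-3,7-dimethyloct-6-en-1-yl]oxy}diphenylsilane | CC(C)=CCC[C@H](C)CCO[Si](c1ccccc1)(c1ccccc1)C(C)(C)C | intermediate
3 | 3-{(3S)-5-[(tert-butyldiphenylsilyl)oxy]-3-methylpentyl}-5,5-dimethyl-1,2,4-trioxolane (ozonide) | CC1(C)OOC(CC[C@H](C)CCO[Si](c2ccccc2)(c2ccccc2)C(C)(C)C)O1 | intermediate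
4 | (4S)-6-[(tert-butyldiphenylsilyl)oxy]-4-methylhexanal | O=CCC[C@H](C)CCO[Si](c1ccccc1)(c1ccccc1)C(C)(C)C | intermediate
5 | isopropenylmagnesium bromide | C=C(C)[Mg]Br | starting material
6 | (3RS,6S)-8-[(tert-butyldiphenylsilyl)oxy]-2,6-dimethyloct-1-en-3-ol | C=C(C)C(O)CC[C@H](C)CCO[Si](c1ccccc1)(c1ccccc1)C(C)(C)C | intermediate
7 | triethyl orthoacetate | CCOC(C)(OCC)OCC | starting material
8 | tert-butyl({(3S)-6-[(1-ethoxyethenyl)oxy]-3,7-dimethyloct-7-en-1-yl}oxy)diphenylsilane (ketene acetal) | C=C(OCC)OC(CC[C@H](C)CCO[Si](c1ccccc1)(c1ccccc1)C(C)(C)C)C(C)=C | intermediate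
9 | ethyl (4E,8S)-10-[(tert-butyldiphenylsilyl)oxy]-4,8-dimethyldec-4-enoate | CCOC(=O)CC/C(C)=C/CC[C@H](C)CCO[Si](c1ccccc1)(c1ccccc1)C(C)(C)C | intermediate
10 | (4E,8S)-10-[(tert-butyldiphenylsilyl)oxy]-4,8-dimethyldec-4-enal | O=CCC/C(C)=C/CC[C@H](C)CCO[Si](c1ccccc1)(c1ccccc1)C(C)(C)C | intermediate
11 | (2R,4E,8S)-2-(anilinooxy)-10-[(tert-butyldiphenylsilyl)oxy]-4,8-dimethyldec-4-enal | O=C[C@H](ONc1ccccc1)C/C(C)=C/CC[C@H](C)CCO[Si](c1ccccc1)(c1ccccc1)C(C)(C)C | intermediate
12 | (2R,4E,8S)-2-(anilinooxy)-10-[(tert-butyldiphenylsilyl)oxy]-4,8-dimethyldec-4-en-1-ol | OC[C@H](ONc1ccccc1)C/C(C)=C/CC[C@H](C)CCO[Si](c1ccccc1)(c1ccccc1)C(C)(C)C | intermediate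
13 | (2R,4E,8S)-10-[(tert-butyldiphenylsilyl)oxy]-4,8-dimethyldec-4-ene-1,2-diol | OC[C@H](O)C/C(C)=C/CC[C@H](C)CCO[Si](c1ccccc1)(c1ccccc1)C(C)(C)C | intermediate
14 | (2R,4E,8S)-10-[(tert-butyldiphenylsilyl)oxy]-2-hydroxy-4,8-dimethyldec-4-en-1-yl 4-methylbenzenesulfonate | Cc1ccc(cc1)S(=O)(=O)OC[C@H](O)C/C(C)=C/CC[C@H](C)CCO[Si](c1ccccc1)(c1ccccc1)C(C)(C)C | intermediate
15 | (2R)-2-{(2E,6S)-8-[(tert-butyldiphenylsilyl)oxy]-2,6-dimethyloct-2-en-1-yl}oxirane | C1O[C@@H]1C/C(C)=C/CC[C@H](C)CCO[Si](c2ccccc2)(c2ccccc2)C(C)(C)C | intermediate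
16 | isobutyronitrile | CC(C)C#N | starting material
17 | (4R,6E,10S)-12-[(tert-butyldiphenylsilyl)oxy]-4-hydroxy-2,2,6,10-tetramethyldodec-6-enenitrile | N#CC(C)(C)C[C@H](O)C/C(C)=C/CC[C@H](C)CCO[Si](c1ccccc1)(c1ccccc1)C(C)(C)C | intermediate
18 | (4R,6E,10S)-4-[(tert-butyldimethylsilyl)oxy]-12-[(tert-butyldiphenylsilyl)oxy]-2,2,6,10-tetramethyldodec-6-enenitrile | N#CC(C)(C)C[C@H](O[Si](C)(C)C(C)(C)C)C/C(C)=C/CC[C@H](C)CCO[Si](c1ccccc1)(c1ccccc1)C(C)(C)C | intermediate
19 | (4R,6E,10S)-4-[(tert-butyldimethylsilyl)oxy]-12-[(tert-butyldiphenylsilyl)oxy]-2,2,6,10-tetramethyldodec-6-enal | O=CC(C)(C)C[C@H](O[Si](C)(C)C(C)(C)C)C/C(C)=C/CC[C@H](C)CCO[Si](c1ccccc1)(c1ccccc1)C(C)(C)C | intermediate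
20 | methyl (2E)-4-(dimethoxyphosphoryl)but-2-enoate | COC(=O)/C=C/CP(=O)(OC)OC | starting material
21 | methyl (2E,4E,8R,10E,14S)-8-[(tert-butyldimethylsilyl)oxy]-16-[(tert-butyldiphenylsilyl)oxy]-6,6,10,14-tetramethylhexadeca-2,4,10-trienoate | COC(=O)/C=C/C=C/C(C)(C)C[C@H](O[Si](C)(C)C(C)(C)C)C/C(C)=C/CC[C@H](C)CCO[Si](c1ccccc1)(c1ccccc1)C(C)(C)C | intermediate
22 | methyl (13S)-2α-[(tert-butyldimethylsilyl)oxy]-15-[(tert-butyldiphenylsilyl)oxy]labd-6-en-17-oate (8β-ester, trans-fused) | CC(C)(C)[Si](c1ccccc1)(c1ccccc1)OCC[C@@H](C)CC[C@H]1[C@@H](C(=O)OC)C=C[C@H]2C(C)(C)C[C@H](O[Si](C)(C)C(C)(C)C)C[C@]12C | intermediate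
23 | methyl (13S)-2α-[(tert-butyldimethylsilyl)oxy]-15-[(tert-butyldiphenylsilyl)oxy]labd-7-en-17-oate | CC(C)(C)[Si](c1ccccc1)(c1ccccc1)OCC[C@@H](C)CC[C@H]1C(C(=O)OC)=CC[C@H]2C(C)(C)C[C@H](O[Si](C)(C)C(C)(C)C)C[C@]12C | intermediate
24 | methyl (13S)-15-[(tert-butyldiphenylsilyl)oxy]-2α-hydroxylabd-7-en-17-oate | CC(C)(C)[Si](c1ccccc1)(c1ccccc1)OCC[C@@H](C)CC[C@H]1C(C(=O)OC)=CC[C@H]2C(C)(C)C[C@H](O)C[C@]12C | intermediate
25 | methyl (13S)-15-[(tert-butyldiphenylsilyl)oxy]-2α-[(phenoxycarbonothioyl)oxy]labd-7-en-17-oate | CC(C)(C)[Si](c1ccccc1)(c1ccccc1)OCC[C@@H](C)CC[C@H]1C(C(=O)OC)=CC[C@H]2C(C)(C)C[C@H](OC(=S)Oc3ccccc3)C[C@]12C | intermediate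
26 | methyl (13S)-15-[(tert-butyldiphenylsilyl)oxy]labd-7-en-17-oate | CC(C)(C)[Si](c1ccccc1)(c1ccccc1)OCC[C@@H](C)CC[C@H]1C(C(=O)OC)=CC[C@H]2C(C)(C)CCC[C@]12C | intermediate
27 | methyl (13S)-15-hydroxylabd-7-en-17-oate | OCC[C@@H](C)CC[C@H]1C(C(=O)OC)=CC[C@H]2C(C)(C)CCC[C@]12C | intermediate
28 | (13S)-15-hydroxylabd-7-en-17-oic acid | OCC[C@@H](C)CC[C@H]1C(C(=O)O)=CC[C@H]2C(C)(C)CCC[C@]12C | intermediate
29 | (13S)-15-acetoxylabd-7-en-17-oic acid | CC(=O)OCC[C@@H](C)CC[C@H]1C(C(=O)O)=CC[C@H]2C(C)(C)CCC[C@]12C | target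

**Totals**

Total step count: 19. Longest linear sequence: 19 steps, from (S)-citronellol.

**Steps most likely to fail**

Step 13. The unactivated alkene may add so slowly that polymerisation of the dienoate competes, or the tether may fold endo to a comparable extent and erode the trans ring fusion. The fallback sets out from nitrile 18 and returns at 23.
- Addition of MeLi to 18 and hydrolysis of the ketimine would give (5R,7E,11S)-5-[(tert-butyldimethylsilyl)oxy]-13-[(tert-butyldiphenylsilyl)oxy]-3,3,7,11-tetramethyltridec-7-en-2-one F1.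
- Its lithium enolate (LiN(i-Pr)2) would react with dimethyl 2-(methoxymethylidene)malonate by addition–elimination and lactonisation to give methyl 6-{(4R,6E,10S)-4-[(tert-butyldimethylsilyl)oxy]-12-[(tert-butyldiphenylsilyl)oxy]-2,6,10-trimethyldodec-6-en-2-yl}-2-oxo-2H-pyran-3-carboxylate F2.
- Heating F2 would bring about the intramolecular inverse-demand Diels–Alder reaction of this far more electron-poor diene across C9=C10 with loss of CO2, giving methyl (13S)-2α-[(tert-butyldimethylsilyl)oxy]-15-[(tert-butyldiphenylsilyl)oxy]labda-5,7-dien-17-oate F3.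
- In F3, C5 is sp2, so no ring-fusion selectivity is asked of the cycloaddition, while C9 and C10 still follow from the E alkene and the C2 group.
- Hydrogenation of the 5,6-bond from the α-face (H2, Pd/C, EtOAc), opposite the C10 and axial C4 methyl groups as in the saturation of homoannular 5,7-dienes, would then give 23.

Step 6. Nitrosobenzene may undergo an ene reaction with the trisubstituted alkene, the aldehyde may self-condense, or the α-oxy aldehyde may partly racemise before reduction. The fallback sets out from ester 9 and returns at diol 13.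
- Saponification (LiOH, THF–H2O) would give (4E,8S)-10-[(tert-butyldiphenylsilyl)oxy]-4,8-dimethyldec-4-enoic acid F4.
- Acylation of (R)-4-benzyl-1,3-oxazolidin-2-one through the pivaloyl mixed anhydride (PivCl, Et3N, LiCl) would give (4R)-4-benzyl-3-{(4E,8S)-10-[(tert-butyldiphenylsilyl)oxy]-4,8-dimethyldec-4-enoyl}-1,3-oxazolidin-2-one F5.
- Auxiliary-controlled hydroxylation of the sodium enolate (NaN(SiMe3)2, then 3-phenyl-2-(phenylsulfonyl)oxaziridine, −78 °C), on the face opposite the benzyl group, would give (4R)-4-benzyl-3-{(2R,4E,8S)-10-[(tert-butyldiphenylsilyl)oxy]-2-hydroxy-4,8-dimethyldec-4-enoyl}-1,3-oxazolidin-2-one F6.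
- Reductive removal of the auxiliary with LiBH4 would give 13.

Step 12. Addition to the neopentyl-type aldehyde may be sluggish, or the new C5=C6 bond may form with incomplete E selectivity. The fallback sets out from aldehyde 19 and returns at triene 21.
- Takai iodo-olefination (CrCl2, CHI3, THF) would give (1E,5R,7E,11S)-5-[(tert-butyldimethylsilyl)oxy]-13-[(tert-butyldiphenylsilyl)oxy]-1-iodo-3,3,7,11-tetramethyltrideca-1,7-diene F7.
- Heck coupling of F7 with methyl acrylate (Pd(OAc)2, K2CO3, Bu4NCl, DMF) would build the (2E,4E)-dienoate with both alkene geometries set by the coupling, giving 21.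

**Further compounds**

F1 | step 13 | (5R,7E,11S)-5-[(tert-butyldimethylsilyl)oxy]-13-[(tert-butyldiphenylsilyl)oxy]-3,3,7,11-tetramethyltridec-7-en-2-one | CC(=O)C(C)(C)C[C@H](O[Si](C)(C)C(C)(C)C)C/C(C)=C/CC[C@H](C)CCO[Si](c1ccccc1)(c1ccccc1)C(C)(C)C
F2 | step 13 | methyl 6-{(4R,6E,10S)-4-[(tert-butyldimethylsilyl)oxy]-12-[(tert-butyldiphenylsilyl)oxy]-2,6,10-trimethyldodec-6-en-2-yl}-2-oxo-2H-pyran-3-carboxylate | COC(=O)C1=CC=C(OC1=O)C(C)(C)C[C@H](O[Si](C)(C)C(C)(C)C)C/C(C)=C/CC[C@H](C)CCO[Si](c2ccccc2)(c2ccccc2)C(C)(C)C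
F3 | step 13 | methyl (13S)-2α-[(tert-butyldimethylsilyl)oxy]-15-[(tert-butyldiphenylsilyl)oxy]labda-5,7-dien-17-oate | CC(C)(C)[Si](c1ccccc1)(c1ccccc1)OCC[C@@H](C)CC[C@H]1C(C(=O)OC)=CC=C2C(C)(C)C[C@H](O[Si](C)(C)C(C)(C)C)C[C@]12C
F4 | step 6 | (4E,8S)-10-[(tert-butyldiphenylsilyl)oxy]-4,8-dimethyldec-4-enoic acid | OC(=O)CC/C(C)=C/CC[C@H](C)CCO[Si](c1ccccc1)(c1ccccc1)C(C)(C)C
F5 | step 6 | (4R)-4-benzyl-3-{(4E,8S)-10-[(tert-butyldiphenylsilyl)oxy]-4,8-dimethyldec-4-enoyl}-1,3-oxazolidin-2-one | O=C(CC/C(C)=C/CC[C@H](C)CCO[Si](c1ccccc1)(c1ccccc1)C(C)(C)C)N1[C@H](Cc2ccccc2)COC1=O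
F6 | step 6 | (4R)-4-benzyl-3-{(2R,4E,8S)-10-[(tert-butyldiphenylsilyl)oxy]-2-hydroxy-4,8-dimethyldec-4-enoyl}-1,3-oxazolidin-2-one | O=C([C@H](O)C/C(C)=C/CC[C@H](C)CCO[Si](c1ccccc1)(c1ccccc1)C(C)(C)C)N1[C@H](Cc2ccccc2)COC1=O
F7 | step 12 | (1E,5R,7E,11S)-5-[(tert-butyldimethylsilyl)oxy]-13-[(tert-butyldiphenylsilyl)oxy]-1-iodo-3,3,7,11-tetramethyltrideca-1,7-diene | I/C=C/C(C)(C)C[C@H](O[Si](C)(C)C(C)(C)C)C/C(C)=C/CC[C@H](C)CCO[Si](c1ccccc1)(c1ccccc1)C(C)(C)C
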